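**Plan**
1. Numbering: lactam carbonyl C1, chain C2–C15 (C15 = benzylic carbinol), arene C16–C21 with C15 on C16, oxygen on C18 and C21, nitrogen on C20. The 19-membered lactam ring (N, C1–C16, C21, C20) holds the (2E,4Z)-diene C2=C3–C4=C5; its central C3–C4 single bond joins two olefins that can each be built with defined geometry on separate chain ends, so this bond is cut first (Stille), after tracing the hydroquinone back to the arene dimethyl ether and C15–OH to a silyl ether.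
2. Further cuts of the open chain: N–C1 (anilide from (E)-3-iodo-2-methylacrylic acid), C4–C5 (one-carbon alkyne homologation, then stannylation and hydrozirconation), C6–C7 (syn aldol), C8=C9 (Wittig), C10–C11 and C14–C15 (two (Z)-crotylborations), C11–C12 (hydroformylation), C12–O (enamine α-oxygenation).
3. Forward: the chain grows linearly from 2,5-dimethoxy-3-nitrobenzaldehyde (C15) to the C4 vinylstannane; nitro is reduced and the aniline acylated; the macrocycle is the only ring formed and closes at C3–C4; quinone formation, desilylation and reduction finish.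
4. Stereochemistry: 14S,15R and 10S,11R from (Z)-crotyl-B(Ipc)2 made from (−)-α-pinene (closed transition state; the second addition is matched with the Felkin bias of C12); 12S from an (S)-diarylprolinol silyl ether catalyst; 6S,7R from the (R)-benzyloxazolidinone boron enolate; 8E from a stabilised ylide, 4Z from syn hydrozirconation and protonolysis, 2E from the iodoacrylic acid.

Key step: step 22

Assumption: the aryl oxygens are carried as methyl ethers and the anilide nitrogen as a nitro group; the final hydroquinone re-oxidises in air, so the last step and its work-up are run under argon.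
Abbreviations: TBS = tert-butyldimethylsilyl, TES = triethylsilyl, Ipc = isopinocampheyl, Ar = 2,5-dimethoxy-3-nitrophenyl. Locants C4–C21 in the text follow the numbering of line 1.

**Route**

Step 1
Reactants: 1 2-hydroxy-5-methoxybenzaldehyde
Product: 2 2-hydroxy-5-methoxy-3-nitrobenzaldehyde
Conditions: HNO3 (1.05 equiv), AcOH, 10–15 °C
Reagents that add atoms: nitric acid, O[N+](=O)[O-]
Why: Electrophilic aromatic nitration goes to C3, the position ortho to the phenol and meta to the formyl group, because the para position of the phenol is blocked by the methoxy group.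

Step 2
Reactants: 2 2-hydroxy-5-methoxy-3-nitrobenzaldehyde
Product: 3 2,5-dimethoxy-3-nitrobenzaldehyde
Conditions: MeI, K2CO3, DMF, 50 °C
Reagents that add atoms: iodomethane, CI
Why: Williamson O-methylation of the acidic ortho-nitrophenoxide is a plain SN2 alkylation and gives the dimethyl ether that is unmasked to the quinone only at the end.

Step 3
Reactants: 3 2,5-dimethoxy-3-nitrobenzaldehyde
Product: 5 (1R,2S)-1-(2,5-dimethoxy-3-nitrophenyl)-2-methylbut-3-en-1-ol, via diisopinocampheylborinate 4 (not isolated)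
Conditions: cis-2-butene, n-BuLi, KOt-Bu, THF, −78 to −45 °C; (+)-Ipc2BOMe (from (−)-α-pinene), −78 °C; BF3·OEt2; then 3, −78 °C; NaOH, H2O2, 0 °C to rt
Reagents that add atoms: cis-but-2-ene, C/C=C\C
Why: Brown asymmetric crotylboration proceeds through a closed chair transition state, so the Z-crotyl geometry gives the 14,15-syn relationship and the Ipc groups from (−)-α-pinene should deliver the crotyl unit to the Re face of the aldehyde, setting 15R and 14S.

Step 4
Reactants: 5 (1R,2S)-homoallylic alcohol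
Product: 6 tert-butyl{[(1R,2S)-1-(2,5-dimethoxy-3-nitrophenyl)-2-methylbut-3-en-1-yl]oxy}dimethylsilane
Conditions: TBSOTf, 2,6-lutidine, CH2Cl2, 0 °C
Reagents that add atoms: tert-butyldimethylsilyl trifluoromethanesulfonate, CC(C)(C)[Si](C)(C)OS(=O)(=O)C(F)(F)F
Why: Silylation of the hindered benzylic alcohol with the silyl triflate gives an ether that prevents lactol formation in the next step and should last until after the quinone is made.

Step 5
Reactants: 6 TBS ether of 5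
Product: 7 (4S,5R)-5-[(tert-butyldimethylsilyl)oxy]-5-(2,5-dimethoxy-3-nitrophenyl)-4-methylpentanal
Conditions: Rh(acac)(CO)2 (2 mol %), Xantphos (4 mol %), CO/H2 (1:1, 10 bar), toluene, 70 °C
Reagents that add atoms: carbon monoxide, [C-]#[O+]
Why: Linear-selective rhodium-catalysed hydroformylation of a monosubstituted alkene with a wide-bite-angle diphosphine places the new formyl carbon (C11) at the terminus, the allylic branch at C14 reinforces the linear preference, and nitroarene and silyl ether are not expected to react with the rhodium hydride under CO.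

Step 6
Reactants: 7 C11 aldehyde
Product: 8 (2S,4S,5R)-5-[(tert-butyldimethylsilyl)oxy]-5-(2,5-dimethoxy-3-nitrophenyl)-4-methyl-1-oxopentan-2-yl benzoate
Conditions: (S)-2-[diphenyl(trimethylsilyloxy)methyl]pyrrolidine (10 mol %), dibenzoyl peroxide, hydroquinone (10 mol %), THF, 0 °C to rt; used at once
Reagents that add atoms: dibenzoyl peroxide, O=C(OOC(=O)c1ccccc1)c1ccccc1
Why: Enamine-catalysed asymmetric α-benzoyloxylation of an aldehyde: the E-enamine attacks a peroxide oxygen on the face away from the diphenyl(silyloxy)methyl group of the (S)-catalyst, which should set 12S under catalyst control, the C14 and C15 centres being too remote to interfere.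

Step 7
Reactants: 8 α-benzoyloxy aldehyde
Product: 11 (3S,4R,5S,7S,8R)-8-[(tert-butyldimethylsilyl)oxy]-8-(2,5-dimethoxy-3-nitrophenyl)-3,7-dimethyloct-1-ene-4,5-diol, via diisopinocampheylborinate 9 (not isolated), via hydroxy benzoate 10 (not isolated)
Conditions: (Z)-crotyl-B(Ipc)2 (made as in step 3 from cis-2-butene, n-BuLi, KOt-Bu, (+)-Ipc2BOMe, BF3·OEt2), THF, −78 °C; NaOH, H2O2, 0 °C; then K2CO3, MeOH, rt
Reagents that add atoms: cis-but-2-ene, C/C=C\C
Why: Brown crotylboration again gives the 10,11-syn pair from the Z-reagent, its Re-face delivery coincides with the Felkin–Anh preference of the α-acyloxy aldehyde for the 11,12-anti product (matched pair, 10S and 11R), and the methanolysis removes the benzoate on whichever oxygen it sits after work-up.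

Step 8
Reactants: 11 C11,C12-diol
Product: 12 tert-butyl{[(1R,2S,4S,5R,6S)-1-(2,5-dimethoxy-3-nitrophenyl)-4,5-dimethoxy-2,6-dimethyloct-7-en-1-yl]oxy}dimethylsilane
Conditions: Me3OBF4 (excess), 1,8-bis(dimethylamino)naphthalene, 4 Å molecular sieves, CH2Cl2, rt
Reagents that add atoms: trimethyloxonium tetrafluoroborate, C[O+](C)C.F[B-](F)(F)F
Why: O-Methylation with a trialkyloxonium salt and a non-nucleophilic amine etherifies both secondary hydroxyls without generating alkoxides, which avoids silyl migration and attack on the nitroanisole ring.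

Step 9
Reactants: 12 bis(methyl ether)
Product: 14 (2R,3R,4S,6S,7R)-7-[(tert-butyldimethylsilyl)oxy]-7-(2,5-dimethoxy-3-nitrophenyl)-3,4-dimethoxy-2,6-dimethylheptanal, via ozonide 13 (not isolated)
Conditions: O3, CH2Cl2, −78 °C; PPh3, −78 °C to rt
Reagents that add atoms: ozone, [O-][O+]=O
Why: Ozonolysis with reductive work-up cleaves the only alkene (the nitro-deactivated arene reacts far more slowly) and gives the C9 aldehyde under neutral conditions that should not epimerise C10.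

Step 10
Reactants: 14 C9 aldehyde
Product: 15 (2E,4S,5R,6S,8S,9R)-9-[(tert-butyldimethylsilyl)oxy]-9-(2,5-dimethoxy-3-nitrophenyl)-5,6-dimethoxy-2,4,8-trimethylnon-2-enal
Conditions: Ph3P=C(Me)CHO, toluene, 90 °C
Reagents that add atoms: 2-(triphenylphosphoranylidene)propanal, CC(C=O)=P(c1ccccc1)(c1ccccc1)c1ccccc1
Why: Wittig olefination with a stabilised formyl ylide is E-selective and gives the trisubstituted 8E olefin directly at the enal oxidation level.

Step 11
Reactants: 15 C7 enal; 16 (R)-4-benzyl-3-propionyloxazolidin-2-one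
Product: 19 (4R)-4-benzyl-3-[(2R,3R,4E,6S,7R,8S,10S,11R)-11-[(tert-butyldimethylsilyl)oxy]-11-(2,5-dimethoxy-3-nitrophenyl)-3-hydroxy-7,8-dimethoxy-2,4,6,10-tetramethylundec-4-enoyl]oxazolidin-2-one, via dibutylboron Z-enolate 17 (not isolated), via boron aldolate 18 (not isolated)
Conditions: 16, Bu2BOTf, Et3N, CH2Cl2, −78 to 0 °C; 15, −78 to 0 °C; pH 7 buffer, MeOH, H2O2, 0 °C
Reagents that add atoms: none
Why: Evans syn aldol: the Z-boron enolate adds through a Zimmerman–Traxler chair with the auxiliary dipole opposed to the enolate oxygen, so the (R)-benzyl group fixes the 6,7-syn pair with 7R (and the C6 methyl that becomes 6S in the target) irrespective of the remote centres of the enal.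

Step 12
Reactants: 19 aldol adduct
Product: 20 C7 triethylsilyl ether of 19
Conditions: TESOTf, 2,6-lutidine, CH2Cl2, −78 to 0 °C
Reagents that add atoms: triethylsilyl trifluoromethanesulfonate, CC[Si](CC)(CC)OS(=O)(=O)C(F)(F)F
Why: Silyl ether formation masks the C7 hydroxyl with a group that buffered fluoride can later remove while the C15 TBS ether stays.

Step 13
Reactants: 20 TES-protected imide
Product: 21 (2S,3R,4E,6S,7R,8S,10S,11R)-11-[(tert-butyldimethylsilyl)oxy]-11-(2,5-dimethoxy-3-nitrophenyl)-7,8-dimethoxy-2,4,6,10-tetramethyl-3-[(triethylsilyl)oxy]undec-4-en-1-ol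
Conditions: LiBH4, MeOH (1 equiv), THF, 0 °C
Reagents that add atoms: none
Why: Reductive cleavage of the N-acyloxazolidinone by borohydride attack at the exocyclic carbonyl gives the C5 primary alcohol, and LiBH4 at 0 °C should leave the nitroarene and both silyl ethers alone.

Step 14
Reactants: 21 C5 alcohol
Product: 22 (2R,3R,4E,6S,7R,8S,10S,11R)-11-[(tert-butyldimethylsilyl)oxy]-11-(2,5-dimethoxy-3-nitrophenyl)-7,8-dimethoxy-2,4,6,10-tetramethyl-3-[(triethylsilyl)oxy]undec-4-enal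
Conditions: Dess–Martin periodinane, NaHCO3, CH2Cl2, 0 °C to rt
Reagents that add atoms: none
Why: Dess–Martin oxidation under buffered, non-basic conditions gives the α-methyl-β-silyloxy aldehyde without epimerisation at C6 or β-elimination.

Step 15
Reactants: 22 C5 aldehyde
Product: 23 (3S,4R,5E,7S,8R,9S,11S,12R)-12-[(tert-butyldimethylsilyl)oxy]-12-(2,5-dimethoxy-3-nitrophenyl)-8,9-dimethoxy-3,5,7,11-tetramethyl-4-[(triethylsilyl)oxy]dodec-5-en-1-yne
Conditions: dimethyl (1-diazo-2-oxopropyl)phosphonate, K2CO3, MeOH, 0 °C to rt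
Reagents that add atoms: dimethyl (1-diazo-2-oxopropyl)phosphonate, COP(=O)(OC)C(=[N+]=[N-])C(C)=O
Why: Ohira–Bestmann (Seyferth–Gilbert) homologation adds C4 as the terminal alkyne carbon through a diazoalkene and 1,2-hydride shift under carbonate conditions mild enough to keep the C6 configuration.

Step 16
Reactants: 23 terminal alkyne
Product: 24 tributyl[(3S,4R,5E,7S,8R,9S,11S,12R)-12-[(tert-butyldimethylsilyl)oxy]-12-(2,5-dimethoxy-3-nitrophenyl)-8,9-dimethoxy-3,5,7,11-tetramethyl-4-[(triethylsilyl)oxy]dodec-5-en-1-yn-1-yl]stannane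
Conditions: Bu3SnOMe, ZnBr2 (5 mol %), THF, rt; used crude
Reagents that add atoms: tributyltin methoxide, CCCC[Sn](CCCC)(CCCC)OC
Why: Zinc-catalysed stannylation of a terminal alkyne with a tin alkoxide forms the alkynylstannane with loss of methanol and needs no lithium base, which the nitroarene would not tolerate.

Step 17
Reactants: 24 alkynylstannane
Product: 26 tributyl[(1Z,3S,4R,5E,7S,8R,9S,11S,12R)-12-[(tert-butyldimethylsilyl)oxy]-12-(2,5-dimethoxy-3-nitrophenyl)-8,9-dimethoxy-3,5,7,11-tetramethyl-4-[(triethylsilyl)oxy]dodeca-1,5-dien-1-yl]stannane, via 1-stannyl-1-zirconocenyl alkene 25 (not isolated)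
Conditions: Cp2Zr(H)Cl (1.5 equiv), THF, rt, 20 min; then H2O
Reagents that add atoms: none
Why: Hydrozirconation of an alkynylstannane followed by protonolysis: syn addition of Zr–H puts zirconium on C4 beside tin and hydrogen on C5, and stereoretentive protonation of the C–Zr bond leaves tin cis to C6 (4Z), the short exposure at room temperature being chosen so that the nitro group is expected to survive.

Step 18
Reactants: 26 Z-vinylstannane
Product: 27 (1Z,3S,4R,5E,7S,8R,9S,11S,12R)-12-[(tert-butyldimethylsilyl)oxy]-12-(2,5-dimethoxy-3-nitrophenyl)-8,9-dimethoxy-3,5,7,11-tetramethyl-1-(tributylstannyl)dodeca-1,5-dien-4-ol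
Conditions: HF·pyridine, pyridine, THF, 0 °C
Reagents that add atoms: none
Why: Pyridine-buffered fluoride desilylation removes the less hindered TES ether selectively and is not acidic enough to protodestannylate the vinylstannane or cleave the C15 TBS ether.

Step 19
Reactants: 27 C7 alcohol
Product: 29 (1Z,3S,4R,5E,7S,8R,9S,11S,12R)-12-[(tert-butyldimethylsilyl)oxy]-12-(2,5-dimethoxy-3-nitrophenyl)-8,9-dimethoxy-3,5,7,11-tetramethyl-1-(tributylstannyl)dodeca-1,5-dien-4-yl carbamate, via N-trichloroacetyl carbamate 28 (not isolated)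
Conditions: Cl3CC(O)NCO, CH2Cl2, 0 °C; then K2CO3, MeOH, 0 °C to rt
Reagents that add atoms: trichloroacetyl isocyanate, O=C=NC(=O)C(Cl)(Cl)Cl
Why: Carbamoylation by addition of the hindered allylic alcohol to the acyl isocyanate and methanolysis of the trichloroacetyl group gives the primary carbamate under conditions inert to the C–Sn bond.

Step 20
Reactants: 29 nitro carbamate
Product: 30 (1Z,3S,4R,5E,7S,8R,9S,11S,12R)-12-(3-amino-2,5-dimethoxyphenyl)-12-[(tert-butyldimethylsilyl)oxy]-8,9-dimethoxy-3,5,7,11-tetramethyl-1-(tributylstannyl)dodeca-1,5-dien-4-yl carbamate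
Conditions: Fe powder, NH4Cl, EtOH/H2O (4:1), 60 °C
Reagents that add atoms: none
Why: Béchamp-type reduction of the nitroarene by iron metal at near-neutral pH gives the aniline and should spare the vinylstannane, both olefins, the carbamate and the silyl ether.

Step 21
Reactants: 30 aniline; 31 (E)-3-iodo-2-methylprop-2-enoic acid
Product: 33 (1Z,3S,4R,5E,7S,8R,9S,11S,12R)-12-[(tert-butyldimethylsilyl)oxy]-12-{3-[(E)-3-iodo-2-methylacrylamido]-2,5-dimethoxyphenyl}-8,9-dimethoxy-3,5,7,11-tetramethyl-1-(tributylstannyl)dodeca-1,5-dien-4-yl carbamate, via (E)-3-iodo-2-methylacryloyl chloride 32 (not isolated)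
Conditions: 31, (COCl)2, cat. DMF, CH2Cl2, 0 °C to rt, concentrate; then 30, pyridine, CH2Cl2, 0 °C
Reagents that add atoms: none
Why: N-Acylation of the aniline with the acid chloride is selective over the far less nucleophilic carbamate nitrogen, pyridine traps HCl before it can cleave the C–Sn bond, and the 2E geometry of the acid is carried over unchanged.

Step 22
Reactants: 33 open-chain (E)-iodoacrylanilide carrying the C4 (Z)-vinylstannane
Product: 34 19-membered lactam (2E,4Z,6S,7R,8E,10S,11R,12S,14S,15R) with C7 carbamate; C15 TBS ether; arene as 18,21-dimethyl ether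
Conditions: Pd2(dba)3 (0.2 equiv), AsPh3 (1.6 equiv), i-Pr2NEt, degassed DMF, 1 mM by slow addition, rt to 40 °C
Reagents that add atoms: none
Why: Zerovalent palladium carrying the weakly donating AsPh3 adds oxidatively to the C3–I bond with retention, the C4 vinylstannane transmetallates with retention to a divalent palladium dialkenyl that holds both chain ends, and reductive elimination forms C3–C4 and releases Bu3SnI. The closest known reaction type is the macrocyclic Stille coupling of a vinyl iodide with a Z-vinylstannane that leaves an E,Z-diene inside a large ring. The 19-membered ring (N, C1–C16, C21, C20) closes by intramolecular transmetallation to a palladacycle followed by ring-contracting reductive elimination between two sp2 carbons, both olefins ending up endocyclic. No stereocentre is created, and the 2E and 4Z geometries come from compound 31 and from step 17 and are kept because every elementary step is stereoretentive. The step needs ring closure to win over oligomerisation and the 4Z olefin not to isomerise, which high dilution with slow addition, the fast transmetallation of the arsine-ligated catalyst near room temperature and the conformational restriction by the 8E olefin and the anilide should secure. The base-free medium is not expected to affect the carbamate NH2, the anilide N–H or the C15 silyl ether.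

Step 23
Reactants: 34 macrocyclic dimethoxyarene
Product: 35 C15 TBS ether of the 18,21-quinone lactam
Conditions: (NH4)2Ce(NO3)6, MeCN/H2O, 0 °C
Reagents that add atoms: water, O
Why: Oxidative demethylation of a 1,4-dimethoxyarene by tetravalent cerium takes place on the electron-rich amido-substituted ring in preference to the diene and carbamate, while the silyl ether shields the benzylic C15 position from oxidation.

Step 24
Reactants: 35 quinone TBS ether
Product: 36 C15-hydroxy 18,21-quinone lactam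
Conditions: HF·pyridine, THF, 0 °C to rt
Reagents that add atoms: none
Why: Fluoride-mediated desilylation frees the C15 alcohol under mildly acidic conditions that the quinone, diene and carbamate are expected to tolerate.

Step 25
Reactants: 36 quinone
Product: 37 target hydroquinone lactam CNP0532580.1 (2E,4Z,6S,7R,8E,10S,11R,12S,14S,15R)
Conditions: Na2S2O4, EtOAc/H2O, rt, argon
Reagents that add atoms: none
Why: Dithionite reduction is a two-electron, two-proton reduction of the quinone to the hydroquinone that touches no other functional group and no stereocentre.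

**Compound list**
1 | 2-hydroxy-5-methoxybenzaldehyde | COc1ccc(O)c(C=O)c1 | starting material
2 | 2-hydroxy-5-methoxy-3-nitrobenzaldehyde | COc1cc(C=O)c(O)c([N+](=O)[O-])c1 | intermediate
3 | 2,5-dimethoxy-3-nitrobenzaldehyde | COc1cc(C=O)c(OC)c([N+](=O)[O-])c1 | intermediate
4 | (1R,2S)-1-(2,5-dimethoxy-3-nitrophenyl)-2-methylbut-3-en-1-yl diisopinocampheylborinate | C=C[C@H](C)[C@@H](OB([C@H]1C[C@H]2C[C@H](C2(C)C)[C@@H]1C)[C@H]1C[C@H]2C[C@H](C2(C)C)[C@@H]1C)c1cc(OC)cc([N+](=O)[O-])c1OC | intermediate (not isolated)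
5 | (1R,2S)-1-(2,5-dimethoxy-3-nitrophenyl)-2-methylbut-3-en-1-ol | C=C[C@H](C)[C@@H](O)c1cc(OC)cc([N+](=O)[O-])c1OC | intermediate
6 | tert-butyl{[(1R,2S)-1-(2,5-dimethoxy-3-nitrophenyl)-2-methylbut-3-en-1-yl]oxy}dimethylsilane | C=C[C@H](C)[C@@H](O[Si](C)(C)C(C)(C)C)c1cc(OC)cc([N+](=O)[O-])c1OC | intermediate
7 | (4S,5R)-5-[(tert-butyldimethylsilyl)oxy]-5-(2,5-dimethoxy-3-nitrophenyl)-4-methylpentanal | O=CCC[C@H](C)[C@@H](O[Si](C)(C)C(C)(C)C)c1cc(OC)cc([N+](=O)[O-])c1OC | intermediate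
8 | (2S,4S,5R)-5-[(tert-butyldimethylsilyl)oxy]-5-(2,5-dimethoxy-3-nitrophenyl)-4-methyl-1-oxopentan-2-yl benzoate | O=C[C@@H](OC(=O)c1ccccc1)C[C@H](C)[C@@H](O[Si](C)(C)C(C)(C)C)c1cc(OC)cc([N+](=O)[O-])c1OC | intermediate
9 | O4-diisopinocampheylborinate of compound 10 | C=C[C@H](C)[C@@H](OB([C@H]1C[C@H]2C[C@H](C2(C)C)[C@@H]1C)[C@H]1C[C@H]2C[C@H](C2(C)C)[C@@H]1C)[C@@H](OC(=O)c1ccccc1)C[C@H](C)[C@@H](O[Si](C)(C)C(C)(C)C)c1cc(OC)cc([N+](=O)[O-])c1OC | intermediate (not isolated)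
10 | (3S,4R,5S,7S,8R)-8-[(tert-butyldimethylsilyl)oxy]-8-(2,5-dimethoxy-3-nitrophenyl)-4-hydroxy-3,7-dimethyloct-1-en-5-yl benzoate | C=C[C@H](C)[C@@H](O)[C@@H](OC(=O)c1ccccc1)C[C@H](C)[C@@H](O[Si](C)(C)C(C)(C)C)c1cc(OC)cc([N+](=O)[O-])c1OC | intermediate (not isolated)
11 | (3S,4R,5S,7S,8R)-8-[(tert-butyldimethylsilyl)oxy]-8-(2,5-dimethoxy-3-nitrophenyl)-3,7-dimethyloct-1-ene-4,5-diol | C=C[C@H](C)[C@@H](O)[C@@H](O)C[C@H](C)[C@@H](O[Si](C)(C)C(C)(C)C)c1cc(OC)cc([N+](=O)[O-])c1OC | intermediate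
12 | tert-butyl{[(1R,2S,4S,5R,6S)-1-(2,5-dimethoxy-3-nitrophenyl)-4,5-dimethoxy-2,6-dimethyloct-7-en-1-yl]oxy}dimethylsilane | C=C[C@H](C)[C@@H](OC)[C@@H](OC)C[C@H](C)[C@@H](O[Si](C)(C)C(C)(C)C)c1cc(OC)cc([N+](=O)[O-])c1OC | intermediate
13 | 3-[(2R,3R,4S,6S,7R)-7-[(tert-butyldimethylsilyl)oxy]-7-(2,5-dimethoxy-3-nitrophenyl)-3,4-dimethoxy-6-methylheptan-2-yl]-1,2,4-trioxolane (both epimers at the ring carbon) | O1OCOC1[C@H](C)[C@@H](OC)[C@@H](OC)C[C@H](C)[C@@H](O[Si](C)(C)C(C)(C)C)c1cc(OC)cc([N+](=O)[O-])c1OC | intermediate (not isolated)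
14 | (2R,3R,4S,6S,7R)-7-[(tert-butyldimethylsilyl)oxy]-7-(2,5-dimethoxy-3-nitrophenyl)-3,4-dimethoxy-2,6-dimethylheptanal | O=C[C@H](C)[C@@H](OC)[C@@H](OC)C[C@H](C)[C@@H](O[Si](C)(C)C(C)(C)C)c1cc(OC)cc([N+](=O)[O-])c1OC | intermediate
15 | (2E,4S,5R,6S,8S,9R)-9-[(tert-butyldimethylsilyl)oxy]-9-(2,5-dimethoxy-3-nitrophenyl)-5,6-dimethoxy-2,4,8-trimethylnon-2-enal | O=C/C(C)=C/[C@H](C)[C@@H](OC)[C@@H](OC)C[C@H](C)[C@@H](O[Si](C)(C)C(C)(C)C)c1cc(OC)cc([N+](=O)[O-])c1OC | intermediate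
16 | (R)-4-benzyl-3-propionyloxazolidin-2-one | CCC(=O)N1[C@H](Cc2ccccc2)COC1=O | starting material
17 | (Z)-dibutylboron enolate of compound 16 | C/C=C(\OB(CCCC)CCCC)N1[C@H](Cc2ccccc2)COC1=O | intermediate (not isolated)
18 | O3-dibutylboron aldolate of compound 19 | O=C(N1[C@H](Cc2ccccc2)COC1=O)[C@H](C)[C@@H](OB(CCCC)CCCC)/C(C)=C/[C@H](C)[C@@H](OC)[C@@H](OC)C[C@H](C)[C@@H](O[Si](C)(C)C(C)(C)C)c1cc(OC)cc([N+](=O)[O-])c1OC | intermediate (not isolated)
19 | (4R)-4-benzyl-3-[(2R,3R,4E,6S,7R,8S,10S,11R)-11-[(tert-butyldimethylsilyl)oxy]-11-(2,5-dimethoxy-3-nitrophenyl)-3-hydroxy-7,8-dimethoxy-2,4,6,10-tetramethylundec-4-enoyl]oxazolidin-2-one | O=C(N1[C@H](Cc2ccccc2)COC1=O)[C@H](C)[C@@H](O)/C(C)=C/[C@H](C)[C@@H](OC)[C@@H](OC)C[C@H](C)[C@@H](O[Si](C)(C)C(C)(C)C)c1cc(OC)cc([N+](=O)[O-])c1OC | intermediate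
20 | (4R)-4-benzyl-3-[(2R,3R,4E,6S,7R,8S,10S,11R)-11-[(tert-butyldimethylsilyl)oxy]-11-(2,5-dimethoxy-3-nitrophenyl)-7,8-dimethoxy-2,4,6,10-tetramethyl-3-[(triethylsilyl)oxy]undec-4-enoyl]oxazolidin-2-one | O=C(N1[C@H](Cc2ccccc2)COC1=O)[C@H](C)[C@@H](O[Si](CC)(CC)CC)/C(C)=C/[C@H](C)[C@@H](OC)[C@@H](OC)C[C@H](C)[C@@H](O[Si](C)(C)C(C)(C)C)c1cc(OC)cc([N+](=O)[O-])c1OC | intermediate
21 | (2S,3R,4E,6S,7R,8S,10S,11R)-11-[(tert-butyldimethylsilyl)oxy]-11-(2,5-dimethoxy-3-nitrophenyl)-7,8-dimethoxy-2,4,6,10-tetramethyl-3-[(triethylsilyl)oxy]undec-4-en-1-ol | OC[C@H](C)[C@@H](O[Si](CC)(CC)CC)/C(C)=C/[C@H](C)[C@@H](OC)[C@@H](OC)C[C@H](C)[C@@H](O[Si](C)(C)C(C)(C)C)c1cc(OC)cc([N+](=O)[O-])c1OC | intermediate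
22 | (2R,3R,4E,6S,7R,8S,10S,11R)-11-[(tert-butyldimethylsilyl)oxy]-11-(2,5-dimethoxy-3-nitrophenyl)-7,8-dimethoxy-2,4,6,10-tetramethyl-3-[(triethylsilyl)oxy]undec-4-enal | O=C[C@H](C)[C@@H](O[Si](CC)(CC)CC)/C(C)=C/[C@H](C)[C@@H](OC)[C@@H](OC)C[C@H](C)[C@@H](O[Si](C)(C)C(C)(C)C)c1cc(OC)cc([N+](=O)[O-])c1OC | intermediate
23 | (3S,4R,5E,7S,8R,9S,11S,12R)-12-[(tert-butyldimethylsilyl)oxy]-12-(2,5-dimethoxy-3-nitrophenyl)-8,9-dimethoxy-3,5,7,11-tetramethyl-4-[(triethylsilyl)oxy]dodec-5-en-1-yne | C#C[C@H](C)[C@@H](O[Si](CC)(CC)CC)/C(C)=C/[C@H](C)[C@@H](OC)[C@@H](OC)C[C@H](C)[C@@H](O[Si](C)(C)C(C)(C)C)c1cc(OC)cc([N+](=O)[O-])c1OC | intermediate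
24 | tributyl[(3S,4R,5E,7S,8R,9S,11S,12R)-12-[(tert-butyldimethylsilyl)oxy]-12-(2,5-dimethoxy-3-nitrophenyl)-8,9-dimethoxy-3,5,7,11-tetramethyl-4-[(triethylsilyl)oxy]dodec-5-en-1-yn-1-yl]stannane | CCCC[Sn](CCCC)(CCCC)C#C[C@H](C)[C@@H](O[Si](CC)(CC)CC)/C(C)=C/[C@H](C)[C@@H](OC)[C@@H](OC)C[C@H](C)[C@@H](O[Si](C)(C)C(C)(C)C)c1cc(OC)cc([N+](=O)[O-])c1OC | intermediate
25 | C4 geminal tributylstannyl chlorozirconocenyl alkene from compound 24 (tin cis to C6) | CCCC[Sn](CCCC)(CCCC)/C(=C\[C@H](C)[C@@H](O[Si](CC)(CC)CC)/C(C)=C/[C@H](C)[C@@H](OC)[C@@H](OC)C[C@H](C)[C@@H](O[Si](C)(C)C(C)(C)C)c1cc(OC)cc([N+](=O)[O-])c1OC)[Zr](Cl)(C1C=CC=C1)C1C=CC=C1 | intermediate (not isolated)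
26 | tributyl[(1Z,3S,4R,5E,7S,8R,9S,11S,12R)-12-[(tert-butyldimethylsilyl)oxy]-12-(2,5-dimethoxy-3-nitrophenyl)-8,9-dimethoxy-3,5,7,11-tetramethyl-4-[(triethylsilyl)oxy]dodeca-1,5-dien-1-yl]stannane | CCCC[Sn](CCCC)(CCCC)/C=C\[C@H](C)[C@@H](O[Si](CC)(CC)CC)/C(C)=C/[C@H](C)[C@@H](OC)[C@@H](OC)C[C@H](C)[C@@H](O[Si](C)(C)C(C)(C)C)c1cc(OC)cc([N+](=O)[O-])c1OC | intermediate
27 | (1Z,3S,4R,5E,7S,8R,9S,11S,12R)-12-[(tert-butyldimethylsilyl)oxy]-12-(2,5-dimethoxy-3-nitrophenyl)-8,9-dimethoxy-3,5,7,11-tetramethyl-1-(tributylstannyl)dodeca-1,5-dien-4-ol | CCCC[Sn](CCCC)(CCCC)/C=C\[C@H](C)[C@@H](O)/C(C)=C/[C@H](C)[C@@H](OC)[C@@H](OC)C[C@H](C)[C@@H](O[Si](C)(C)C(C)(C)C)c1cc(OC)cc([N+](=O)[O-])c1OC | intermediate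
28 | N-(trichloroacetyl)carbamate of compound 27 | CCCC[Sn](CCCC)(CCCC)/C=C\[C@H](C)[C@@H](OC(=O)NC(=O)C(Cl)(Cl)Cl)/C(C)=C/[C@H](C)[C@@H](OC)[C@@H](OC)C[C@H](C)[C@@H](O[Si](C)(C)C(C)(C)C)c1cc(OC)cc([N+](=O)[O-])c1OC | intermediate (not isolated)
29 | (1Z,3S,4R,5E,7S,8R,9S,11S,12R)-12-[(tert-butyldimethylsilyl)oxy]-12-(2,5-dimethoxy-3-nitrophenyl)-8,9-dimethoxy-3,5,7,11-tetramethyl-1-(tributylstannyl)dodeca-1,5-dien-4-yl carbamate | CCCC[Sn](CCCC)(CCCC)/C=C\[C@H](C)[C@@H](OC(N)=O)/C(C)=C/[C@H](C)[C@@H](OC)[C@@H](OC)C[C@H](C)[C@@H](O[Si](C)(C)C(C)(C)C)c1cc(OC)cc([N+](=O)[O-])c1OC | intermediate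
30 | (1Z,3S,4R,5E,7S,8R,9S,11S,12R)-12-(3-amino-2,5-dimethoxyphenyl)-12-[(tert-butyldimethylsilyl)oxy]-8,9-dimethoxy-3,5,7,11-tetramethyl-1-(tributylstannyl)dodeca-1,5-dien-4-yl carbamate | CCCC[Sn](CCCC)(CCCC)/C=C\[C@H](C)[C@@H](OC(N)=O)/C(C)=C/[C@H](C)[C@@H](OC)[C@@H](OC)C[C@H](C)[C@@H](O[Si](C)(C)C(C)(C)C)c1cc(OC)cc(N)c1OC | intermediate
31 | (E)-3-iodo-2-methylprop-2-enoic acid | C/C(=C\I)C(=O)O | starting material
32 | (E)-3-iodo-2-methylprop-2-enoyl chloride | C/C(=C\I)C(=O)Cl | intermediate (not isolated)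
33 | (1Z,3S,4R,5E,7S,8R,9S,11S,12R)-12-[(tert-butyldimethylsilyl)oxy]-12-{3-[(E)-3-iodo-2-methylacrylamido]-2,5-dimethoxyphenyl}-8,9-dimethoxy-3,5,7,11-tetramethyl-1-(tributylstannyl)dodeca-1,5-dien-4-yl carbamate | CCCC[Sn](CCCC)(CCCC)/C=C\[C@H](C)[C@@H](OC(N)=O)/C(C)=C/[C@H](C)[C@@H](OC)[C@@H](OC)C[C@H](C)[C@@H](O[Si](C)(C)C(C)(C)C)c1cc(OC)cc(NC(=O)/C(C)=C/I)c1OC | intermediate
34 | 19-membered lactam, (2E,4Z,6S,7R,8E,10S,11R,12S,14S,15R), 7-carbamate, 11,12-dimethoxy, 15-O-TBS, arene as 18,21-dimethyl ether | N1C(=O)/C(C)=C/C=C\[C@H](C)[C@@H](OC(N)=O)/C(C)=C/[C@H](C)[C@@H](OC)[C@@H](OC)C[C@H](C)[C@@H](O[Si](C)(C)C(C)(C)C)c2cc(OC)cc1c2OC | intermediate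
35 | 18,21-benzoquinone of the lactam, 15-O-TBS, (2E,4Z,6S,7R,8E,10S,11R,12S,14S,15R) | N1C(=O)/C(C)=C/C=C\[C@H](C)[C@@H](OC(N)=O)/C(C)=C/[C@H](C)[C@@H](OC)[C@@H](OC)C[C@H](C)[C@@H](O[Si](C)(C)C(C)(C)C)C2=CC(=O)C=C1C2=O | intermediate
36 | 18,21-benzoquinone of the lactam with free 15-hydroxyl, (2E,4Z,6S,7R,8E,10S,11R,12S,14S,15R) | N1C(=O)/C(C)=C/C=C\[C@H](C)[C@@H](OC(N)=O)/C(C)=C/[C@H](C)[C@@H](OC)[C@@H](OC)C[C@H](C)[C@@H](O)C2=CC(=O)C=C1C2=O | intermediate
37 | CNP0532580.1, 18,21-hydroquinone lactam, (2E,4Z,6S,7R,8E,10S,11R,12S,14S,15R), 7-carbamate, 11,12-dimethoxy, 15-hydroxy | CO[C@H]1[C@@H](OC)C[C@H](C)[C@@H](O)c2cc(O)cc(c2O)NC(=O)/C(C)=C/C=C\[C@H](C)[C@@H](OC(N)=O)/C(C)=C/[C@@H]1C | target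

**Summary**
Total step count: 25. Longest linear sequence: 25 steps (1 to 37); compounds 16 and 31 are purchased and enter in steps 11 and 21.

Steps most likely to fail:

Step 22 (macrocyclic Stille coupling). Intermolecular coupling may outrun ring closure, the stannane may be lost by protodestannylation, or the 4Z olefin may isomerise during long exposure to palladium. The fallback sets out from aniline 30 and forms the same C3–C4 bond on the open chain: Stille coupling of 30 with acid 31 (Pd2(dba)3, AsPh3, i-Pr2NEt, DMF, rt) gives (2E,4Z,6S,7R,8E,10S,11R,12S,14S,15R)-15-(3-amino-2,5-dimethoxyphenyl)-15-[(tert-butyldimethylsilyl)oxy]-7-(carbamoyloxy)-11,12-dimethoxy-2,6,8,10,14-pentamethylpentadeca-2,4,8-trienoic acid F9. The ring is then closed at N–C1 by macrolactamisation (bis(2-oxo-3-oxazolidinyl)phosphinic chloride, i-Pr2NEt, toluene, high dilution, 80 °C), which returns to the route at 34.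

Step 6 (α-benzoyloxylation). The α-acyloxy aldehyde may racemise at C12 or eliminate benzoate on handling, or the peroxide may oxidise the amine catalyst and stop turnover. The fallback sets out from aldehyde 7 and fixes C12 by an auxiliary instead of a catalyst.
- Pinnick oxidation (NaClO2, NaH2PO4, 2-methyl-2-butene, t-BuOH/H2O) gives (4S,5R)-5-[(tert-butyldimethylsilyl)oxy]-5-(2,5-dimethoxy-3-nitrophenyl)-4-methylpentanoic acid F1.
- Acylation of (S)-4-benzyloxazolidin-2-one through the pivaloyl mixed anhydride (PivCl, Et3N, LiCl, THF) gives (4S)-4-benzyl-3-[(4S,5R)-5-[(tert-butyldimethylsilyl)oxy]-5-(2,5-dimethoxy-3-nitrophenyl)-4-methylpentanoyl]oxazolidin-2-one F2.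
- Enolate hydroxylation (NaHMDS, THF, −78 °C; 2-(phenylsulfonyl)-3-phenyloxaziridine) gives (4S)-4-benzyl-3-[(2S,4S,5R)-5-[(tert-butyldimethylsilyl)oxy]-5-(2,5-dimethoxy-3-nitrophenyl)-2-hydroxy-4-methylpentanoyl]oxazolidin-2-one F3.
- Methylation (Me3OBF4, 1,8-bis(dimethylamino)naphthalene) gives (4S)-4-benzyl-3-[(2S,4S,5R)-5-[(tert-butyldimethylsilyl)oxy]-5-(2,5-dimethoxy-3-nitrophenyl)-2-methoxy-4-methylpentanoyl]oxazolidin-2-one F4.
- LiBH4 reduction gives (2S,4S,5R)-5-[(tert-butyldimethylsilyl)oxy]-5-(2,5-dimethoxy-3-nitrophenyl)-2-methoxy-4-methylpentan-1-ol F5.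
- Dess–Martin oxidation gives (2S,4S,5R)-5-[(tert-butyldimethylsilyl)oxy]-5-(2,5-dimethoxy-3-nitrophenyl)-2-methoxy-4-methylpentanal F6.
- Crotylboration with the reagent of step 7 gives (3S,4R,5S,7S,8R)-8-[(tert-butyldimethylsilyl)oxy]-8-(2,5-dimethoxy-3-nitrophenyl)-5-methoxy-3,7-dimethyloct-1-en-4-ol F7.
- Methylation of the remaining hydroxyl (Me3OBF4, 1,8-bis(dimethylamino)naphthalene) returns to the route at 12.

Step 17 (hydrozirconation). The zirconium hydride may attack the nitro group, or the vinylstannane may be lost by protodestannylation at the aqueous quench. The fallback sets out from aldehyde 22 and avoids the alkyne. Stork–Zhao olefination ((iodomethyl)triphenylphosphonium iodide, NaHMDS, THF, −78 °C) gives (1Z,3S,4R,5E,7S,8R,9S,11S,12R)-12-[(tert-butyldimethylsilyl)oxy]-12-(2,5-dimethoxy-3-nitrophenyl)-1-iodo-8,9-dimethoxy-3,5,7,11-tetramethyl-4-[(triethylsilyl)oxy]dodeca-1,5-diene F8. Palladium-catalysed stannylation with retention ((Bu3Sn)2, Pd(PPh3)4, toluene, 80 °C) returns to the route at 26.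

**Further compounds**
F1 | step 6 | (4S,5R)-5-[(tert-butyldimethylsilyl)oxy]-5-(2,5-dimethoxy-3-nitrophenyl)-4-methylpentanoic acid | OC(=O)CC[C@H](C)[C@@H](O[Si](C)(C)C(C)(C)C)c1cc(OC)cc([N+](=O)[O-])c1OC
F2 | step 6 | (4S)-4-benzyl-3-[(4S,5R)-5-[(tert-butyldimethylsilyl)oxy]-5-(2,5-dimethoxy-3-nitrophenyl)-4-methylpentanoyl]oxazolidin-2-one | O=C(CC[C@H](C)[C@@H](O[Si](C)(C)C(C)(C)C)c1cc(OC)cc([N+](=O)[O-])c1OC)N1[C@@H](Cc2ccccc2)COC1=O
F3 | step 6 | (4S)-4-benzyl-3-[(2S,4S,5R)-5-[(tert-butyldimethylsilyl)oxy]-5-(2,5-dimethoxy-3-nitrophenyl)-2-hydroxy-4-methylpentanoyl]oxazolidin-2-one | O=C([C@@H](O)C[C@H](C)[C@@H](O[Si](C)(C)C(C)(C)C)c1cc(OC)cc([N+](=O)[O-])c1OC)N1[C@@H](Cc2ccccc2)COC1=O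
F4 | step 6 | (4S)-4-benzyl-3-[(2S,4S,5R)-5-[(tert-butyldimethylsilyl)oxy]-5-(2,5-dimethoxy-3-nitrophenyl)-2-methoxy-4-methylpentanoyl]oxazolidin-2-one | O=C([C@@H](OC)C[C@H](C)[C@@H](O[Si](C)(C)C(C)(C)C)c1cc(OC)cc([N+](=O)[O-])c1OC)N1[C@@H](Cc2ccccc2)COC1=O
F5 | step 6 | (2S,4S,5R)-5-[(tert-butyldimethylsilyl)oxy]-5-(2,5-dimethoxy-3-nitrophenyl)-2-methoxy-4-methylpentan-1-ol | OC[C@@H](OC)C[C@H](C)[C@@H](O[Si](C)(C)C(C)(C)C)c1cc(OC)cc([N+](=O)[O-])c1OC
F6 | step 6 | (2S,4S,5R)-5-[(tert-butyldimethylsilyl)oxy]-5-(2,5-dimethoxy-3-nitrophenyl)-2-methoxy-4-methylpentanal | O=C[C@@H](OC)C[C@H](C)[C@@H](O[Si](C)(C)C(C)(C)C)c1cc(OC)cc([N+](=O)[O-])c1OC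
F7 | step 6 | (3S,4R,5S,7S,8R)-8-[(tert-butyldimethylsilyl)oxy]-8-(2,5-dimethoxy-3-nitrophenyl)-5-methoxy-3,7-dimethyloct-1-en-4-ol | C=C[C@H](C)[C@@H](O)[C@@H](OC)C[C@H](C)[C@@H](O[Si](C)(C)C(C)(C)C)c1cc(OC)cc([N+](=O)[O-])c1OC
F8 | step 17 | (1Z,3S,4R,5E,7S,8R,9S,11S,12R)-12-[(tert-butyldimethylsilyl)oxy]-12-(2,5-dimethoxy-3-nitrophenyl)-1-iodo-8,9-dimethoxy-3,5,7,11-tetramethyl-4-[(triethylsilyl)oxy]dodeca-1,5-diene | I/C=C\[C@H](C)[C@@H](O[Si](CC)(CC)CC)/C(C)=C/[C@H](C)[C@@H](OC)[C@@H](OC)C[C@H](C)[C@@H](O[Si](C)(C)C(C)(C)C)c1cc(OC)cc([N+](=O)[O-])c1OC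
F9 | step 22 | (2E,4Z,6S,7R,8E,10S,11R,12S,14S,15R)-15-(3-amino-2,5-dimethoxyphenyl)-15-[(tert-butyldimethylsilyl)oxy]-7-(carbamoyloxy)-11,12-dimethoxy-2,6,8,10,14-pentamethylpentadeca-2,4,8-trienoic acid | OC(=O)/C(C)=C/C=C\[C@H](C)[C@@H](OC(N)=O)/C(C)=C/[C@H](C)[C@@H](OC)[C@@H](OC)C[C@H](C)[C@@H](O[Si](C)(C)C(C)(C)C)c1cc(OC)cc(N)c1OC
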